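**Plan**

1. Numbering used throughout: 1,4-benzodioxine O1–C2(CH2OH)–C3(aryl)–O4–C4a … C6(side chain) … C8(OMe)–C8a. The retrosynthesis first returns three groups to the ester level (allylic alcohol ← ethyl enoate, C2–CH2OH ← N-acyl oxazolidinone, phenol ← pivalate). It then cuts the dioxane ring at two bonds at once, C2–C3 and O4–C4a.
2. What allows this: C3 with O4 is a benzylic carbinol, i.e. the C=O of syringaldehyde. C2 is the α-carbon of a glycolate carried on O1 (its CH2OH is a reduced carboxyl). C4a is the arene carbon ortho to the O1-bearing C8a. The ring is therefore a formal [4+2] of an aldehyde C=O with a C2–O1–C8a–C4a unit that is nucleophilic at C2 (enolate) and electrophilic at C4a (C–Br, from 5-bromovanillin).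
3. Forward: 5-bromovanillin is olefinated and O-alkylated with a bromoacetyl oxazolidinone. One flask then joins this piece to pivaloyl-protected syringaldehyde by boron aldol addition and palladium-catalysed O-arylation, which closes the only new ring. Two hydride reductions finish the synthesis.
4. Stereochemistry: both stereocentres come from the auxiliary-controlled syn-aldol (syn adduct = trans ring; the (R)-4-benzyloxazolidinone leads to 2S,3S after reduction). The E-alkene comes from the stabilised ylide. The ring regiochemistry comes from the position of Br next to the phenol oxygen.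

Key step: step 5

**Route**

Step 1
Reactants: 1 5-bromovanillin (3-bromo-4-hydroxy-5-methoxybenzaldehyde); 2 ethyl (triphenylphosphoranylidene)acetate
Product: 3 ethyl (E)-3-(3-bromo-4-hydroxy-5-methoxyphenyl)prop-2-enoate
Conditions: toluene, 90 °C
Reagents that add atoms: none
Why: Wittig olefination with a stabilised ylide tolerates the free phenol and should give the E-enoate, which also removes the aldehyde that would otherwise compete as an aldol acceptor in step 5.

Step 2
Reactants: 4 (R)-4-benzyl-1,3-oxazolidin-2-one; 5 bromoacetyl bromide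
Product: 6 (R)-4-benzyl-3-(2-bromoacetyl)-1,3-oxazolidin-2-one
Conditions: n-BuLi, THF, −78 °C; then 5, −78 → 0 °C
Reagents that add atoms: none
Why: N-acylation of the lithiated oxazolidinone with an acid bromide is the standard entry to N-(haloacetyl) imides and leaves the existing stereocentre untouched.

Step 3
Reactants: 3 ethyl (E)-3-(3-bromo-4-hydroxy-5-methoxyphenyl)prop-2-enoate; 6 (R)-4-benzyl-3-(2-bromoacetyl)-1,3-oxazolidin-2-one
Product: 7 ethyl (E)-3-[4-{2-[(4R)-4-benzyl-2-oxo-1,3-oxazolidin-3-yl]-2-oxoethoxy}-3-bromo-5-methoxyphenyl]prop-2-enoate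
Conditions: K2CO3, MeCN, rt
Reagents that add atoms: none
Why: Williamson ether synthesis, in which the phenoxide should displace the strongly activated α-bromide by SN2 faster than it attacks the imide carbonyl, placing the glycolate on the oxygen flanked by Br and OMe and so fixing the regiochemistry of the later ring.

Step 4
Reactants: 8 syringaldehyde (4-hydroxy-3,5-dimethoxybenzaldehyde)
Product: 9 4-formyl-2,6-dimethoxyphenyl 2,2-dimethylpropanoate
Conditions: pivaloyl chloride, Et3N, DMAP (cat.), CH2Cl2, 0 °C → rt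
Reagents that add atoms: pivaloyl chloride, CC(C)(C)C(Cl)=O
Why: DMAP-catalysed acylation of the hindered phenol gives an ester that should survive the boron and palladium chemistry, makes the aldehyde more electrophilic, and is removed by the final hydride step.

Step 5
Reactants: 7 ethyl (E)-3-[4-{2-[(4R)-4-benzyl-2-oxo-1,3-oxazolidin-3-yl]-2-oxoethoxy}-3-bromo-5-methoxyphenyl]prop-2-enoate; 9 4-formyl-2,6-dimethoxyphenyl 2,2-dimethylpropanoate
Product: 13 ethyl (E)-3-[(2R,3S)-2-{[(4R)-4-benzyl-2-oxo-1,3-oxazolidin-3-yl]carbonyl}-3-[3,5-dimethoxy-4-(pivaloyloxy)phenyl]-8-methoxy-2,3-dihydro-1,4-benzodioxin-6-yl]prop-2-enoate, via Z-boron enolate 10 (not isolated), via boron aldolate 11 (not isolated), via syn-aldol 12 (not isolated)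
Conditions: n-Bu2BOTf (1.2 equiv), i-Pr2NEt (1.4 equiv), CH2Cl2, −78 → 0 °C; 9, −78 → 0 °C; MeOH, then evaporate; same flask: Pd(OAc)2 (5 mol %), 2-(di-tert-butylphosphino)-1,1'-binaphthyl (6 mol %), K3PO4 (3 equiv), toluene, 60 °C
Reagents that add atoms: none
Why: Proposed new method: soft enolisation of the α-aryloxy imide gives the Z-boron enolate 10, which adds to aldehyde 9 through a closed six-membered chair (Zimmerman–Traxler) transition state to the boron aldolate 11 and so forms the C2–C3 bond; methanolysis frees the carbinol 12, zerovalent palladium then inserts into the C–Br bond ortho to the glycolate oxygen, the hydroxyl is deprotonated on the metal by K3PO4, and C–O reductive elimination from the seven-membered oxapalladacycle forms the O4–C4a bond. The closest known reaction types are the boron-mediated syn-aldol of N-glycolyl oxazolidinones (Evans aldol) and the palladium-catalysed intramolecular etherification of 2-(2-bromophenoxy)alkanols to 1,4-benzodioxanes (Buchwald–Hartwig type); running them as one flask operation, a formal [4+2] annulation of an aldehyde C=O with an enolisable C–O–C=C–Br unit, is what is new. The dioxane ring is closed in a 6-exo mode at the sp2 carbon C4a, with bromide leaving outside the ring. Both stereocentres are set in the aldol event: the Z-enolate geometry gives the 2,3-syn adduct, which maps onto the trans ring, and the benzyl group of the (R)-oxazolidinone, held in the dipole-opposed conformation, blocks one enolate face so that the (2R,3S) adduct should form; the C–O coupling breaks no bond at either centre. Needed are chemoselective enolisation (only the imide has acidic α-hydrogens), ring closure faster than retro-aldol cleavage or β-hydride elimination (weak insoluble base so that the alkoxide exists only on palladium, a bulky dialkylbiarylphosphine, a six-membered ring, the more electrophilic pivalate-bearing aldehyde) and no butyl transfer from boron (borinate removed with the methanol). Any epimerisation at the carbonyl-bearing C2 converges on the more stable trans ring, and stray diastereomers stay separable because the auxiliary is still attached.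

Step 6
Reactants: 13 ethyl (E)-3-[(2R,3S)-2-{[(4R)-4-benzyl-2-oxo-1,3-oxazolidin-3-yl]carbonyl}-3-[3,5-dimethoxy-4-(pivaloyloxy)phenyl]-8-methoxy-2,3-dihydro-1,4-benzodioxin-6-yl]prop-2-enoate
Product: 14 ethyl (E)-3-[(2S,3S)-3-[3,5-dimethoxy-4-(pivaloyloxy)phenyl]-2-(hydroxymethyl)-8-methoxy-2,3-dihydro-1,4-benzodioxin-6-yl]prop-2-enoate
Conditions: LiBH4 (1.5 equiv), H2O (1 equiv), THF/Et2O, 0 °C
Reagents that add atoms: none
Why: Reductive cleavage of the N-acyl oxazolidinone by hydride attack at the more electrophilic exocyclic α-aryloxy carbonyl should give the primary alcohol and free auxiliary 4 faster than the conjugated ethyl ester or the hindered pivalate react, and without enolising the adjacent stereocentre.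

Step 7
Reactants: 14 ethyl (E)-3-[(2S,3S)-3-[3,5-dimethoxy-4-(pivaloyloxy)phenyl]-2-(hydroxymethyl)-8-methoxy-2,3-dihydro-1,4-benzodioxin-6-yl]prop-2-enoate
Product: 15 (E)-3-[(2S,3S)-3-(4-hydroxy-3,5-dimethoxyphenyl)-2-(hydroxymethyl)-8-methoxy-2,3-dihydro-1,4-benzodioxin-6-yl]prop-2-en-1-ol
Conditions: i-Bu2AlH (7 equiv), CH2Cl2, −78 → 0 °C; aq. potassium sodium tartrate
Reagents that add atoms: none
Why: Ester reduction with i-Bu2AlH should convert the enoate in 1,2-fashion into the E-allylic alcohol and cleave the aryl pivalate in the same operation, with neither stereocentre involved.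

**Compound list**

1 | 5-bromovanillin (3-bromo-4-hydroxy-5-methoxybenzaldehyde) | COc1cc(C=O)cc(Br)c1O | starting material
2 | ethyl (triphenylphosphoranylidene)acetate | CCOC(=O)C=P(c1ccccc1)(c1ccccc1)c1ccccc1 | starting material
3 | ethyl (E)-3-(3-bromo-4-hydroxy-5-methoxyphenyl)prop-2-enoate | CCOC(=O)/C=C/c1cc(Br)c(O)c(OC)c1 | intermediate
4 | (R)-4-benzyl-1,3-oxazolidin-2-one | O=C1N[C@H](Cc2ccccc2)CO1 | starting material
5 | bromoacetyl bromide | O=C(Br)CBr | starting material
6 | (R)-4-benzyl-3-(2-bromoacetyl)-1,3-oxazolidin-2-one | O=C(CBr)N1C(=O)OC[C@H]1Cc1ccccc1 | intermediate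
7 | ethyl (E)-3-[4-{2-[(4R)-4-benzyl-2-oxo-1,3-oxazolidin-3-yl]-2-oxoethoxy}-3-bromo-5-methoxyphenyl]prop-2-enoate | CCOC(=O)/C=C/c1cc(Br)c(OCC(=O)N2C(=O)OC[C@H]2Cc3ccccc3)c(OC)c1 | intermediate
8 | syringaldehyde (4-hydroxy-3,5-dimethoxybenzaldehyde) | COc1cc(C=O)cc(OC)c1O | starting material
9 | 4-formyl-2,6-dimethoxyphenyl 2,2-dimethylpropanoate | COc1cc(C=O)cc(OC)c1OC(=O)C(C)(C)C | intermediate
10 | Z-di-n-butylboron enolate of 7: ethyl (E)-3-[4-({(Z)-2-[(4R)-4-benzyl-2-oxo-1,3-oxazolidin-3-yl]-2-[(dibutylboranyl)oxy]ethenyl}oxy)-3-bromo-5-methoxyphenyl]prop-2-enoate (not isolated) | CCOC(=O)/C=C/c1cc(Br)c(O/C=C(\OB(CCCC)CCCC)N2C(=O)OC[C@H]2Cc3ccccc3)c(OC)c1 | intermediate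
11 | di-n-butylboron aldolate of 12 (O-dibutylboryl derivative at the benzylic oxygen; not isolated) | COc1cc([C@H](OB(CCCC)CCCC)[C@@H](Oc2c(Br)cc(/C=C/C(=O)OCC)cc2OC)C(=O)N3C(=O)OC[C@H]3Cc4ccccc4)cc(OC)c1OC(=O)C(C)(C)C | intermediate
12 | syn-aldol: ethyl (E)-3-[4-({(2R,3S)-1-[(4R)-4-benzyl-2-oxo-1,3-oxazolidin-3-yl]-3-[3,5-dimethoxy-4-(pivaloyloxy)phenyl]-3-hydroxy-1-oxopropan-2-yl}oxy)-3-bromo-5-methoxyphenyl]prop-2-enoate (not isolated) | COc1cc([C@H](O)[C@@H](Oc2c(Br)cc(/C=C/C(=O)OCC)cc2OC)C(=O)N3C(=O)OC[C@H]3Cc4ccccc4)cc(OC)c1OC(=O)C(C)(C)C | intermediate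
13 | ethyl (E)-3-[(2R,3S)-2-{[(4R)-4-benzyl-2-oxo-1,3-oxazolidin-3-yl]carbonyl}-3-[3,5-dimethoxy-4-(pivaloyloxy)phenyl]-8-methoxy-2,3-dihydro-1,4-benzodioxin-6-yl]prop-2-enoate (trans) | COc1cc([C@@H]2Oc3cc(/C=C/C(=O)OCC)cc(OC)c3O[C@H]2C(=O)N4C(=O)OC[C@H]4Cc5ccccc5)cc(OC)c1OC(=O)C(C)(C)C | intermediate
14 | ethyl (E)-3-[(2S,3S)-3-[3,5-dimethoxy-4-(pivaloyloxy)phenyl]-2-(hydroxymethyl)-8-methoxy-2,3-dihydro-1,4-benzodioxin-6-yl]prop-2-enoate | COc1cc([C@@H]2Oc3cc(/C=C/C(=O)OCC)cc(OC)c3O[C@H]2CO)cc(OC)c1OC(=O)C(C)(C)C | intermediate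
15 | (E)-3-[(2S,3S)-3-(4-hydroxy-3,5-dimethoxyphenyl)-2-(hydroxymethyl)-8-methoxy-2,3-dihydro-1,4-benzodioxin-6-yl]prop-2-en-1-ol | COc1cc([C@@H]2Oc3cc(/C=C/CO)cc(OC)c3O[C@H]2CO)cc(OC)c1O | target

**Summary**

Total step count: 7. Longest linear sequence: 5 steps (steps 1, 3, 5, 6, 7 from 5-bromovanillin; equally steps 2, 3, 5, 6, 7 from the oxazolidinone).

**Steps most likely to fail**

1. Step 5 (proposed new method). Once the carbinol is free, the basic palladium stage may trigger retro-aldol cleavage and re-addition before the ring closes, eroding the benzylic configuration. Palladium alkoxide β-hydride elimination with loss of bromine, or butyl transfer from residual boron, may also divert material. The fallback uses known chemistry and closes the ring at the alcohol oxidation level, where retro-aldol cleavage is impossible. It sets out from 7 and 9. The boron aldol is run alone with the usual oxidative work-up (MeOH, pH 7 buffer, H2O2) and the syn-aldol 12 is isolated. LiBH4 (THF, H2O, 0 °C) then removes the auxiliary to give the bromoaryl 1,3-diol F1. TBSCl and imidazole (CH2Cl2, 0 °C) silylate the primary hydroxyl selectively to give the primary silyl ether F2. Palladium-catalysed intramolecular etherification of the remaining secondary alcohol (Pd(OAc)2, 2-(di-tert-butylphosphino)-1,1'-binaphthyl, Cs2CO3, toluene, 65 °C) should close the ring to the silylated benzodioxane F3. HF·pyridine in THF frees the primary alcohol, and the route is rejoined at 14.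

2. Step 3. The hindered phenoxide may attack the imide carbonyl instead of the CH2Br carbon, transferring the acyl group and losing the auxiliary, or the alkylation may simply be slow. The fallback sets out from 3 and does not need 6. Alkylation with tert-butyl bromoacetate (K2CO3, DMF, rt) gives the tert-butyl aryloxyacetate F4. CF3CO2H in CH2Cl2 cleaves the tert-butyl ester to the aryloxyacetic acid F5. Activation as the mixed pivalic anhydride (pivaloyl chloride, Et3N, THF, −20 °C) and addition of lithiated 4 (n-BuLi, THF, −78 °C) gives the imide, and the route is rejoined at 7.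

3. Step 7. Hydride cleavage of the aryl pivalate, which is flanked by two methoxy groups, may stay incomplete. Long exposure of the electron-rich cinnamyl alcohol to excess aluminium reagent may also cost material. The fallback separates reduction from deprotection and sets out from 14. i-Bu2AlH (3.5 equiv, CH2Cl2, −78 °C) reduces only the enoate and gives the pivalate-protected allylic alcohol F6. Methanolysis of the aryl ester (K2CO3, MeOH, rt) then releases the phenol, and the route is rejoined at 15.

**Further compounds**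

F1 | step 5 | ethyl (E)-3-(3-bromo-4-{[(1S,2S)-1-[3,5-dimethoxy-4-(pivaloyloxy)phenyl]-1,3-dihydroxypropan-2-yl]oxy}-5-methoxyphenyl)prop-2-enoate | COc1cc([C@H](O)[C@@H](Oc2c(Br)cc(/C=C/C(=O)OCC)cc2OC)CO)cc(OC)c1OC(=O)C(C)(C)C
F2 | step 5 | ethyl (E)-3-(3-bromo-4-{[(1S,2S)-3-[(tert-butyldimethylsilyl)oxy]-1-[3,5-dimethoxy-4-(pivaloyloxy)phenyl]-1-hydroxypropan-2-yl]oxy}-5-methoxyphenyl)prop-2-enoate | COc1cc([C@H](O)[C@@H](Oc2c(Br)cc(/C=C/C(=O)OCC)cc2OC)CO[Si](C)(C)C(C)(C)C)cc(OC)c1OC(=O)C(C)(C)C
F3 | step 5 | ethyl (E)-3-[(2S,3S)-2-{[(tert-butyldimethylsilyl)oxy]methyl}-3-[3,5-dimethoxy-4-(pivaloyloxy)phenyl]-8-methoxy-2,3-dihydro-1,4-benzodioxin-6-yl]prop-2-enoate | COc1cc([C@@H]2Oc3cc(/C=C/C(=O)OCC)cc(OC)c3O[C@H]2CO[Si](C)(C)C(C)(C)C)cc(OC)c1OC(=O)C(C)(C)C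
F4 | step 3 | tert-butyl 2-{2-bromo-4-[(E)-3-ethoxy-3-oxoprop-1-en-1-yl]-6-methoxyphenoxy}acetate | CCOC(=O)/C=C/c1cc(Br)c(OCC(=O)OC(C)(C)C)c(OC)c1
F5 | step 3 | 2-{2-bromo-4-[(E)-3-ethoxy-3-oxoprop-1-en-1-yl]-6-methoxyphenoxy}acetic acid | CCOC(=O)/C=C/c1cc(Br)c(OCC(=O)O)c(OC)c1
F6 | step 7 | 4-[(2S,3S)-3-(hydroxymethyl)-7-[(E)-3-hydroxyprop-1-en-1-yl]-5-methoxy-2,3-dihydro-1,4-benzodioxin-2-yl]-2,6-dimethoxyphenyl 2,2-dimethylpropanoate | COc1cc([C@@H]2Oc3cc(/C=C/CO)cc(OC)c3O[C@H]2CO)cc(OC)c1OC(=O)C(C)(C)C
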